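**Retrosynthetic overview**
1. Endgame: aryl O–Si cleavage last; before it, the enol carbamate is converted to the enol sulfate through its lithium enolate, with the C=C geometry kept.
2. Key disconnection: the C2–C3 bond of the octa-1,6-dienyl chain, made by chelation-directed syn-carbocupration of the decalin-bearing O-alkynyl carbamate 9 with the primary alkylcopper from iodide 17, then protonolysis.
3. Enabling feature: the enol unit O–C1H=C2 is an alkyne O–C1≡C2 in disguise. C2 carries two near-identical CH2 arms, so its Z geometry cannot come from enolisation; the carbamate C=O on the C1 oxygen binds copper, sends the alkyl group to C2 (the normally nucleophilic enol carbon, so two donor carbons are joined) and the syn addition fixes the geometry.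
4. Fragments: 9 from (+)-sclareolide (C5, C9, C10 from the chiral pool; ring alkene by lactone opening/elimination; alkylation of a lithium alkynyl carbamate). 17 from 2,5-dihydroxybenzaldehyde and 5-chloro-1-pentyne (carboalumination/benzyl cross-coupling sets the E alkene).
5. No ring is formed in the route: decalin rings A and B come intact from sclareolide, the arene from 2,5-dihydroxybenzaldehyde.

Key step: step 11

Remark: the target is written as the free hydrogen sulfate. Compounds 23 and 24 are drawn in that neutral form but would be handled as salts (Li+/Na+ after step 12, Na+ after ion exchange in step 13), because a free enol hydrogen sulfate hydrolyses readily.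

**Step 1**
Reactants: 1 (+)-sclareolide
Product: 2 methyl 2-[(1S,4aS,8aS)-2,5,5,8a-tetramethyl-1,4,4a,5,6,7,8,8a-octahydronaphthalen-1-yl]acetate
Conditions: conc. H2SO4, MeOH, reflux; chromatography on AgNO3-impregnated silica
Reagents that add atoms: methanol, CO
Why: Acid-catalysed alkyl–oxygen cleavage of the tertiary lactone gives the C8 cation, which should lose the axial 7-H (E1 elimination) to the trisubstituted ring alkene while the acid undergoes Fischer esterification; the three ring stereocentres are untouched and minor alkene isomers would be removed on the silver-doped silica.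

**Step 2**
Reactants: 2 methyl ester
Product: 3 2-[(1S,4aS,8aS)-2,5,5,8a-tetramethyl-1,4,4a,5,6,7,8,8a-octahydronaphthalen-1-yl]ethanol
Conditions: LiAlH4, THF, 0 °C → rt; Fieser work-up
Reagents that add atoms: none
Why: LiAlH4 reduction of an ester to the primary alcohol, to which the isolated trisubstituted alkene is inert.

**Step 3**
Reactants: 3 alcohol
Product: 4 2-[(1S,4aS,8aS)-2,5,5,8a-tetramethyl-1,4,4a,5,6,7,8,8a-octahydronaphthalen-1-yl]ethyl trifluoromethanesulfonate
Conditions: Tf2O, 2,6-lutidine, CH2Cl2, −78 °C; cold filtration through a short silica pad, used at once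
Reagents that add atoms: trifluoromethanesulfonic anhydride, O=S(=O)(OS(=O)(=O)C(F)(F)F)C(F)(F)F
Why: O-triflation of an unhindered primary alcohol with a hindered pyridine base, which should avoid N-alkylation and leave the ring alkene alone at low temperature.

**Step 4**
Reactants: 5 2,2,2-tribromoethanol
Product: 6 2,2,2-tribromoethyl N,N-diisopropylcarbamate
Conditions: ClC(O)N(iPr)2, pyridine, DMAP (cat.), 80 °C
Reagents that add atoms: N,N-diisopropylcarbamoyl chloride, CC(C)N(C(C)C)C(=O)Cl
Why: O-carbamoylation of an alcohol by nucleophilic acyl substitution on a carbamoyl chloride.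

**Step 5**
Reactants: 6 tribromoethyl carbamate; 4 triflate
Product: 9 4-[(1S,4aS,8aS)-2,5,5,8a-tetramethyl-1,4,4a,5,6,7,8,8a-octahydronaphthalen-1-yl]but-1-yn-1-yl N,N-diisopropylcarbamate, via dibromovinyl carbamate 7 (not isolated), via lithium alkynyl carbamate 8 (not isolated)
Conditions: 6, LiN(iPr)2 (1.05 equiv), THF, −78 °C; n-BuLi (2.1 equiv), −78 → −40 °C; then 4, −78 → −20 °C
Reagents that add atoms: none
Why: Dehydrobromination gives the dibromovinyl carbamate, a Corey–Fuchs-type bromine–lithium exchange/elimination gives the lithium alkynyl carbamate, and SN2 alkylation of this acetylide by the primary triflate should proceed cold, the hindered diisopropylcarbamoyl group resisting the lithium reagents.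

**Step 6**
Reactants: 10 2,5-dihydroxybenzaldehyde
Product: 11 2,5-bis(triisopropylsilyloxy)benzaldehyde
Conditions: iPr3SiOTf (2.3 equiv), 2,6-lutidine, CH2Cl2, 0 °C → rt
Reagents that add atoms: triisopropylsilyl trifluoromethanesulfonate, CC(C)[Si](OS(=O)(=O)C(F)(F)F)(C(C)C)C(C)C
Why: O-silylation of both phenols, the silyl triflate being reactive enough for the hydrogen-bonded ortho phenol.

**Step 7**
Reactants: 11 aldehyde
Product: 12 [2,5-bis(triisopropylsilyloxy)phenyl]methanol
Conditions: NaBH4, EtOH/THF, 0 °C, short reaction time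
Reagents that add atoms: none
Why: NaBH4 reduction of the aldehyde, kept cold and brief so that the bulky silyl group should not migrate from the phenol to the new alkoxide.

**Step 8**
Reactants: 12 benzylic alcohol
Product: 13 2-(chloromethyl)-1,4-bis(triisopropylsilyloxy)benzene
Conditions: PPh3, N-chlorosuccinimide, THF, 0 °C → rt
Reagents that add atoms: N-chlorosuccinimide, O=C1CCC(=O)N1Cl
Why: Appel-type chlorination of a benzylic alcohol under neutral conditions that the aryl silyl ethers tolerate.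

**Step 9**
Reactants: 14 5-chloro-1-pentyne; 13 benzylic chloride
Product: 16 2-[(2E)-6-chloro-3-methylhex-2-en-1-yl]-1,4-bis(triisopropylsilyloxy)benzene, via alkenylalane 15 (not isolated)
Conditions: AlMe3 (2.0 equiv), Cp2ZrCl2 (0.2 equiv), ClCH2CH2Cl, 0 °C → rt; excess AlMe3 and solvent removed in vacuo; then 13, NiCl2(PPh3)2 (5 mol %)/n-BuLi (10 mol %) giving zerovalent nickel, THF, rt
Reagents that add atoms: trimethylaluminium, C[Al](C)C
Why: Negishi zirconium-catalysed carboalumination adds methyl and aluminium syn with methyl on the internal carbon, which fixes the E geometry, and the nickel-catalysed alkenylalane–benzylic chloride cross-coupling proceeds with retention, the primary alkyl chloride being inert to both.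

**Step 10**
Reactants: 16 alkyl chloride
Product: 17 2-[(2E)-6-iodo-3-methylhex-2-en-1-yl]-1,4-bis(triisopropylsilyloxy)benzene
Conditions: NaI, acetone, reflux
Reagents that add atoms: sodium iodide, [Na+].[I-]
Why: Finkelstein halide exchange (SN2) at the primary carbon, driven by precipitation of NaCl.

**Step 11**
Reactants: 17 alkyl iodide; 9 alkynyl carbamate
Product: 21 (1Z,6E)-8-[2,5-bis(triisopropylsilyloxy)phenyl]-6-methyl-2-{2-[(1S,4aS,8aS)-2,5,5,8a-tetramethyl-1,4,4a,5,6,7,8,8a-octahydronaphthalen-1-yl]ethyl}octa-1,6-dien-1-yl N,N-diisopropylcarbamate, via alkylmagnesium iodide 18 (not isolated), via alkylcopper 19 (not isolated), via alkenylcopper 20 (not isolated)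
Conditions: 17 (1.3 equiv), Mg turnings, Et2O, rt; CuI (1.3 equiv), Et2O, −40 °C; 9 (1.0 equiv), −40 → −10 °C; aq. NH4Cl/NH3, −10 °C
Reagents that add atoms: none
Why: The alkylcopper RCu·MgI2 binds the carbamate C=O of 9 and adds syn across the C≡C bond, the alkyl group going to the carbon remote from oxygen and copper to the oxygen-bearing carbon, where it is held in a five-membered Cu···O=C chelate; protonolysis of the C–Cu bond with retention then gives the enol carbamate. The closest known reaction type is the Normant carbocupration as applied to O-alkynyl carbamates and ynamides to make stereodefined enol derivatives. No ring is closed and no stereocentre is formed; the new stereo-element is the trisubstituted enol double bond, whose Z geometry (decalin-ethyl arm cis to oxygen) follows from the syn mode of addition and not from any steric difference between the two CH2 arms. The step needs regioselectivity (alkyl to the carbon that becomes C2) and chemoselectivity: the first is secured by the chelating carbamate on the alkyne oxygen, the second by the inertness of the two unactivated trisubstituted alkenes and the aryl silyl ethers toward an alkylcopper at or below −10 °C. The union joins two donor carbons, since C2 is the nucleophilic carbon of the enol in the product and here receives a carbanion equivalent.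

**Step 12**
Reactants: 21 enol carbamate
Product: 23 (1Z,6E)-8-[2,5-bis(triisopropylsilyloxy)phenyl]-6-methyl-2-{2-[(1S,4aS,8aS)-2,5,5,8a-tetramethyl-1,4,4a,5,6,7,8,8a-octahydronaphthalen-1-yl]ethyl}octa-1,6-dien-1-yl hydrogen sulfate, via lithium enolate 22 (not isolated)
Conditions: MeLi (2.2 equiv), THF, −78 → 0 °C; then SO3·NMe3 (3 equiv), DMF/THF, −40 → 0 °C; pH 7 phosphate buffer/brine
Reagents that add atoms: sulfur trioxide–trimethylamine complex, C[N+](C)(C)S(=O)(=O)[O-]
Why: Nucleophilic cleavage of the enol carbamate by MeLi should release the lithium aldehyde enolate with its double-bond geometry intact, and this enolate, fully substituted at carbon, should be sulfated at oxygen by the sulfur trioxide–amine complex (O-sulfation of a metal enolate).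

**Step 13**
Reactants: 23 bis-silyl enol sulfate
Product: 24 (1Z,6E)-8-(2,5-dihydroxyphenyl)-6-methyl-2-{2-[(1S,4aS,8aS)-2,5,5,8a-tetramethyl-1,4,4a,5,6,7,8,8a-octahydronaphthalen-1-yl]ethyl}octa-1,6-dien-1-yl hydrogen sulfate (target)
Conditions: Bu4NF (2.5 equiv), AcOH (2.5 equiv), degassed THF, 0 °C, argon; cation-exchange resin (Na+ form)
Reagents that add atoms: none
Why: Fluoride-mediated cleavage of the two aryl silyl ethers under buffered, oxygen-free conditions should spare the enol sulfate anion and both alkenes and avoid oxidation of the hydroquinone to the quinone.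

**Compound list**
1 | (+)-sclareolide, (3aR,5aS,9aS,9bR)-3a,6,6,9a-tetramethyldecahydronaphtho[2,1-b]furan-2(1H)-one | CC1(CCC[C@]2([C@H]1CC[C@@]3([C@@H]2CC(=O)O3)C)C)C | starting material
2 | methyl 2-[(1S,4aS,8aS)-2,5,5,8a-tetramethyl-1,4,4a,5,6,7,8,8a-octahydronaphthalen-1-yl]acetate | CC1=CC[C@H]2C(C)(C)CCC[C@]2(C)[C@H]1CC(=O)OC | intermediate
3 | 2-[(1S,4aS,8aS)-2,5,5,8a-tetramethyl-1,4,4a,5,6,7,8,8a-octahydronaphthalen-1-yl]ethanol | CC1=CC[C@H]2C(C)(C)CCC[C@]2(C)[C@H]1CCO | intermediate
4 | 2-[(1S,4aS,8aS)-2,5,5,8a-tetramethyl-1,4,4a,5,6,7,8,8a-octahydronaphthalen-1-yl]ethyl trifluoromethanesulfonate | CC1=CC[C@H]2C(C)(C)CCC[C@]2(C)[C@H]1CCOS(=O)(=O)C(F)(F)F | intermediate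
5 | 2,2,2-tribromoethanol | OCC(Br)(Br)Br | starting material
6 | 2,2,2-tribromoethyl N,N-diisopropylcarbamate | CC(C)N(C(C)C)C(=O)OCC(Br)(Br)Br | intermediate
7 | 2,2-dibromoethenyl N,N-diisopropylcarbamate (not isolated) | CC(C)N(C(C)C)C(=O)OC=C(Br)Br | intermediate
8 | lithium 2-(N,N-diisopropylcarbamoyloxy)ethynide (not isolated) | [Li]C#COC(=O)N(C(C)C)C(C)C | intermediate
9 | 4-[(1S,4aS,8aS)-2,5,5,8a-tetramethyl-1,4,4a,5,6,7,8,8a-octahydronaphthalen-1-yl]but-1-yn-1-yl N,N-diisopropylcarbamate | CC1=CC[C@H]2C(C)(C)CCC[C@]2(C)[C@H]1CCC#COC(=O)N(C(C)C)C(C)C | intermediate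
10 | 2,5-dihydroxybenzaldehyde | O=Cc1cc(O)ccc1O | starting material
11 | 2,5-bis(triisopropylsilyloxy)benzaldehyde | O=Cc1cc(O[Si](C(C)C)(C(C)C)C(C)C)ccc1O[Si](C(C)C)(C(C)C)C(C)C | intermediate
12 | [2,5-bis(triisopropylsilyloxy)phenyl]methanol | OCc1cc(O[Si](C(C)C)(C(C)C)C(C)C)ccc1O[Si](C(C)C)(C(C)C)C(C)C | intermediate
13 | 2-(chloromethyl)-1,4-bis(triisopropylsilyloxy)benzene | ClCc1cc(O[Si](C(C)C)(C(C)C)C(C)C)ccc1O[Si](C(C)C)(C(C)C)C(C)C | intermediate
14 | 5-chloro-1-pentyne | C#CCCCCl | starting material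
15 | [(1E)-5-chloro-2-methylpent-1-en-1-yl]dimethylalane (not isolated) | ClCCC/C(C)=C/[Al](C)C | intermediate
16 | 2-[(2E)-6-chloro-3-methylhex-2-en-1-yl]-1,4-bis(triisopropylsilyloxy)benzene | ClCCC/C(C)=C/Cc1cc(O[Si](C(C)C)(C(C)C)C(C)C)ccc1O[Si](C(C)C)(C(C)C)C(C)C | intermediate
17 | 2-[(2E)-6-iodo-3-methylhex-2-en-1-yl]-1,4-bis(triisopropylsilyloxy)benzene | ICCC/C(C)=C/Cc1cc(O[Si](C(C)C)(C(C)C)C(C)C)ccc1O[Si](C(C)C)(C(C)C)C(C)C | intermediate
18 | {(4E)-6-[2,5-bis(triisopropylsilyloxy)phenyl]-4-methylhex-4-en-1-yl}magnesium iodide (not isolated) | I[Mg]CCC/C(C)=C/Cc1cc(O[Si](C(C)C)(C(C)C)C(C)C)ccc1O[Si](C(C)C)(C(C)C)C(C)C | intermediate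
19 | {(4E)-6-[2,5-bis(triisopropylsilyloxy)phenyl]-4-methylhex-4-en-1-yl}copper, as its MgI2 complex (not isolated) | [Cu]CCC/C(C)=C/Cc1cc(O[Si](C(C)C)(C(C)C)C(C)C)ccc1O[Si](C(C)C)(C(C)C)C(C)C | intermediate
20 | (1E,6E)-8-[2,5-bis(triisopropylsilyloxy)phenyl]-1-(N,N-diisopropylcarbamoyloxy)-6-methyl-2-{2-[(1S,4aS,8aS)-2,5,5,8a-tetramethyl-1,4,4a,5,6,7,8,8a-octahydronaphthalen-1-yl]ethyl}octa-1,6-dien-1-ylcopper (not isolated) | CC1=CC[C@H]2C(C)(C)CCC[C@]2(C)[C@H]1CC/C(=C(\OC(=O)N(C(C)C)C(C)C)[Cu])CCC/C(C)=C/Cc1cc(O[Si](C(C)C)(C(C)C)C(C)C)ccc1O[Si](C(C)C)(C(C)C)C(C)C | intermediate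
21 | (1Z,6E)-8-[2,5-bis(triisopropylsilyloxy)phenyl]-6-methyl-2-{2-[(1S,4aS,8aS)-2,5,5,8a-tetramethyl-1,4,4a,5,6,7,8,8a-octahydronaphthalen-1-yl]ethyl}octa-1,6-dien-1-yl N,N-diisopropylcarbamate | CC1=CC[C@H]2C(C)(C)CCC[C@]2(C)[C@H]1CC/C(=C\OC(=O)N(C(C)C)C(C)C)CCC/C(C)=C/Cc1cc(O[Si](C(C)C)(C(C)C)C(C)C)ccc1O[Si](C(C)C)(C(C)C)C(C)C | intermediate
22 | lithium (1Z,6E)-8-[2,5-bis(triisopropylsilyloxy)phenyl]-6-methyl-2-{2-[(1S,4aS,8aS)-2,5,5,8a-tetramethyl-1,4,4a,5,6,7,8,8a-octahydronaphthalen-1-yl]ethyl}octa-1,6-dien-1-olate (not isolated) | CC1=CC[C@H]2C(C)(C)CCC[C@]2(C)[C@H]1CC/C(=C\O[Li])CCC/C(C)=C/Cc1cc(O[Si](C(C)C)(C(C)C)C(C)C)ccc1O[Si](C(C)C)(C(C)C)C(C)C | intermediate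
23 | (1Z,6E)-8-[2,5-bis(triisopropylsilyloxy)phenyl]-6-methyl-2-{2-[(1S,4aS,8aS)-2,5,5,8a-tetramethyl-1,4,4a,5,6,7,8,8a-octahydronaphthalen-1-yl]ethyl}octa-1,6-dien-1-yl hydrogen sulfate | CC1=CC[C@H]2C(C)(C)CCC[C@]2(C)[C@H]1CC/C(=C\OS(=O)(=O)O)CCC/C(C)=C/Cc1cc(O[Si](C(C)C)(C(C)C)C(C)C)ccc1O[Si](C(C)C)(C(C)C)C(C)C | intermediate
24 | (1Z,6E)-8-(2,5-dihydroxyphenyl)-6-methyl-2-{2-[(1S,4aS,8aS)-2,5,5,8a-tetramethyl-1,4,4a,5,6,7,8,8a-octahydronaphthalen-1-yl]ethyl}octa-1,6-dien-1-yl hydrogen sulfate | CC1=CC[C@H]2C(C)(C)CCC[C@]2(C)[C@H]1CC/C(=C\OS(=O)(=O)O)CCC/C(C)=C/Cc1cc(O)ccc1O | target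

**Step count**
Total: 13 steps. Longest linear sequence: 8 steps (10 → 11 → 12 → 13 → 16 → 17 → 21 → 23 → 24; steps 6–13).

**Steps most likely to fail**

1. Step 11. The primary alkylcopper may decay by β-hydride elimination before it adds. The carbamoyl group may shift from oxygen to the copper-bearing carbon if the adduct warms. A loss of chelation control would give the wrong regiochemistry. Fallback, setting out from 9 and 17 and returning at 21: hydrozirconation of 9 with Cp2Zr(H)Cl (THF, rt; hydride delivered syn to the oxygen-bearing carbon) would give the alkenylzirconocene chloride F1, and iodinolysis (I2, 0 °C) the (E)-2-iodo enol carbamate F2. Separately, 17 with Zn dust and LiCl in THF would give the alkylzinc iodide F3. A Negishi coupling of F2 with F3 (Pd(PPh3)4, zerovalent palladium, THF, 40 °C) would form the same C2–C3 bond with retention of geometry and give 21.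

2. Step 12. MeLi may remove the vinylic hydrogen next to oxygen instead of attacking the hindered carbonyl. The enolate may be sulfonated at carbon, or the ionic enol sulfate may hydrolyse during isolation. Fallback, setting out from 21 and returning at 23: the enolate 22 (formed as in step 12) would be trapped with 2,2,2-trichloroethyl chlorosulfate at −78 °C to give the neutral, chromatographable 2,2,2-trichloroethyl sulfate diester F4. Reductive removal of the trichloroethyl group (Zn dust, HCO2NH4, MeOH, rt) would then give 23.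

3. Step 1. Proton loss from the C8 cation may be unselective (exocyclic or tetrasubstituted alkene), and acid may equilibrate the product toward the tetrasubstituted isomer. Fallback, setting out from 1 and returning at 2, with the alkene position fixed by construction:
   - Saponification (KOH, MeOH/H2O) and O-methylation of the carboxylate (MeI, DMF) would give the hydroxy ester F5.
   - SOCl2/pyridine at −78 °C eliminates only toward the methyl group, since the equatorial chlorosulfite has no anti-periplanar ring hydrogen, and would give the exocyclic alkene F6.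
   - Ozonolysis (O3, CH2Cl2, −78 °C; Me2S) would give the C8 ketone F7.
   - Kinetic deprotonation at the C7 methylene (KN(SiMe3)2, THF, −78 °C) and trapping with PhNTf2 would give the enol triflate F8 with the double bond locked at C7–C8.
   - Coupling with MeMgBr catalysed by Fe(acac)3 (THF, −30 °C) would install the methyl group and give 2.

**Further compounds**
F1 | step 11 | chlorobis(cyclopentadienyl){(1E)-1-(N,N-diisopropylcarbamoyloxy)-4-[(1S,4aS,8aS)-2,5,5,8a-tetramethyl-1,4,4a,5,6,7,8,8a-octahydronaphthalen-1-yl]but-1-en-2-yl}zirconium | CC1=CC[C@H]2C(C)(C)CCC[C@]2(C)[C@H]1CC/C(=C\OC(=O)N(C(C)C)C(C)C)[Zr](Cl)(C1C=CC=C1)C1C=CC=C1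
F2 | step 11 | (1E)-2-iodo-4-[(1S,4aS,8aS)-2,5,5,8a-tetramethyl-1,4,4a,5,6,7,8,8a-octahydronaphthalen-1-yl]but-1-en-1-yl N,N-diisopropylcarbamate | CC1=CC[C@H]2C(C)(C)CCC[C@]2(C)[C@H]1CC/C(I)=C\OC(=O)N(C(C)C)C(C)C
F3 | step 11 | {(4E)-6-[2,5-bis(triisopropylsilyloxy)phenyl]-4-methylhex-4-en-1-yl}zinc iodide | I[Zn]CCC/C(C)=C/Cc1cc(O[Si](C(C)C)(C(C)C)C(C)C)ccc1O[Si](C(C)C)(C(C)C)C(C)C
F4 | step 12 | (1Z,6E)-8-[2,5-bis(triisopropylsilyloxy)phenyl]-6-methyl-2-{2-[(1S,4aS,8aS)-2,5,5,8a-tetramethyl-1,4,4a,5,6,7,8,8a-octahydronaphthalen-1-yl]ethyl}octa-1,6-dien-1-yl 2,2,2-trichloroethyl sulfate | CC1=CC[C@H]2C(C)(C)CCC[C@]2(C)[C@H]1CC/C(=C\OS(=O)(=O)OCC(Cl)(Cl)Cl)CCC/C(C)=C/Cc1cc(O[Si](C(C)C)(C(C)C)C(C)C)ccc1O[Si](C(C)C)(C(C)C)C(C)C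
F5 | step 1 | methyl 2-[(1R,2R,4aS,8aS)-2-hydroxy-2,5,5,8a-tetramethyldecahydronaphthalen-1-yl]acetate | CC1(CCC[C@]2([C@H]1CC[C@]([C@@H]2CC(=O)OC)(O)C)C)C
F6 | step 1 | methyl 2-[(1S,4aS,8aS)-5,5,8a-trimethyl-2-methylidenedecahydronaphthalen-1-yl]acetate | C=C1CC[C@H]2C(C)(C)CCC[C@]2(C)[C@H]1CC(=O)OC
F7 | step 1 | methyl 2-[(1R,4aS,8aS)-5,5,8a-trimethyl-2-oxodecahydronaphthalen-1-yl]acetate | O=C1CC[C@H]2C(C)(C)CCC[C@]2(C)[C@H]1CC(=O)OC
F8 | step 1 | methyl 2-[(1R,4aS,8aS)-5,5,8a-trimethyl-2-(trifluoromethylsulfonyloxy)-1,4,4a,5,6,7,8,8a-octahydronaphthalen-1-yl]acetate | O=S(=O)(OC1=CC[C@H]2C(C)(C)CCC[C@]2(C)[C@H]1CC(=O)OC)C(F)(F)F
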